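**Strategy.** The cyclohexane ring (C1 carbinol, C2 angelate carbon, C3 methyl-bearing epoxide carbon, C4 epoxide CH, C5 CH2, C6 side-chain carbon) is disconnected at C3. The unit C2–C3–C4 is an allyl cation, so C3 is inserted as a dibromocarbene carbon into a cyclopentene whose allylic C1 oxygen already carries an angelate. In one operation, silver-induced electrocyclic opening of the dibromocyclopropane expands the five-membered ring to the cyclohexene, the C1 angelate captures C2 as a temporary cis-fused dioxolanylium ring, and hydrolysis leaves the C2 angelate, the free C1 hydroxyl and a C3 bromide for the methyl group. The precursor is a 6,6-dibromobicyclo[3.1.0]hexane carrying the complete side chain.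

Key step: step 13

Assumption: the MgCl2-catalysed anti-aldol of step 2 follows the chelated-enolate facial sense, so the (R)-auxiliary is used; if the other anti isomer formed, the (S)-auxiliary would be used with no other change. "Target C1–C6" in the Why lines is the ring numbering defined above.

Step 1
Reactants: 1 (R)-4-benzyloxazolidin-2-one; 2 pent-4-enoyl chloride
Product: 4 (R)-4-benzyl-3-(pent-4-enoyl)oxazolidin-2-one, via lithium oxazolidinide 3 (not isolated)
Conditions: n-BuLi, THF, −78 °C; then 2, −78 → 0 °C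
Reagents that add atoms: none
Why: N-acylation of the lithiated oxazolidinone with an acid chloride is the standard preparation of an Evans imide and forms no stereocentre.

Step 2
Reactants: 4 (R)-4-benzyl-3-(pent-4-enoyl)oxazolidin-2-one; 5 (E)-cinnamaldehyde
Product: 7 (R)-4-benzyl-3-[(2S,3S,4E)-2-allyl-3-hydroxy-5-phenylpent-4-enoyl]oxazolidin-2-one, via trimethylsilyl ether 6 (not isolated)
Conditions: MgCl2 (10 mol%), Et3N, Me3SiCl, EtOAc, 23 °C; then CF3CO2H, MeOH
Reagents that add atoms: none
Why: In this MgCl2-catalysed direct Evans anti-aldol the chelated (Z)-magnesium enolate should be attacked on the face away from the benzyl group through a boat-like transition state, which sets the two new centres (target C6 and C1) anti under auxiliary control while silylation of the aldolate drives turnover.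

Step 3
Reactants: 7 (R)-4-benzyl-3-[(2S,3S,4E)-2-allyl-3-hydroxy-5-phenylpent-4-enoyl]oxazolidin-2-one
Product: 8 (2S,3S,4E)-2-allyl-3-hydroxy-N-methoxy-N-methyl-5-phenylpent-4-enamide
Conditions: MeNHOMe·HCl, AlMe3, CH2Cl2, −20 → 0 °C; 1 M HCl work-up
Reagents that add atoms: N,O-dimethylhydroxylamine hydrochloride, CNOC.Cl
Why: Aluminium amide transamination of a β-hydroxy imide to the Weinreb amide is assisted by the free hydroxyl, returns the auxiliary and touches neither stereocentre.

Step 4
Reactants: 8 (2S,3S,4E)-2-allyl-3-hydroxy-N-methoxy-N-methyl-5-phenylpent-4-enamide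
Product: 9 (2S,3S,4E)-2-allyl-N-methoxy-N-methyl-5-phenyl-3-(triethylsilyloxy)pent-4-enamide
Conditions: Et3SiOTf, 2,6-lutidine, CH2Cl2, −78 → 0 °C
Reagents that add atoms: triethylsilyl triflate, CC[Si](CC)(CC)OS(=O)(=O)C(F)(F)F
Why: Silyl ether formation with a silyl triflate and a hindered base protects the hydroxyl for the basic, hydride and ylide steps that follow and forms no stereocentre.

Step 5
Reactants: 9 (2S,3S,4E)-2-allyl-N-methoxy-N-methyl-5-phenyl-3-(triethylsilyloxy)pent-4-enamide
Product: 10 (1S,2S)-N-methoxy-N-methyl-2-(triethylsilyloxy)cyclopent-3-ene-1-carboxamide (silyloxy trans to carboxamide)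
Conditions: second-generation Grubbs catalyst RuCl2(=CHPh)(PCy3)(H2IMes) (3 mol%), CH2Cl2, 40 °C
Reagents that add atoms: none
Why: Ring-closing metathesis of the terminal alkene onto the styryl alkene closes the cyclopentene with loss of styrene, and the anti relationship of the diene becomes the trans relationship on the ring.

Step 6
Reactants: 10 (1S,2S)-N-methoxy-N-methyl-2-(triethylsilyloxy)cyclopent-3-ene-1-carboxamide
Product: 11 (1R,2R,3S,5R)-6,6-dibromo-N-methoxy-N-methyl-2-(triethylsilyloxy)bicyclo[3.1.0]hexane-3-carboxamide (cyclopropane on the face opposite the silyloxy group)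
Conditions: CHBr3, 50% aq. NaOH, BnEt3NCl (cat.), CH2Cl2, 0 °C → rt
Reagents that add atoms: bromoform, BrC(Br)Br
Why: Dibromocarbene generated under phase-transfer conditions adds stereospecifically to the only alkene, mainly anti to the allylic silyloxy group, and since either face gives a cyclopropane with one endo bromide the two new ring-fusion centres have no bearing on the later ring expansion.

Step 7
Reactants: 11 (1R,2R,3S,5R)-6,6-dibromo-N-methoxy-N-methyl-2-(triethylsilyloxy)bicyclo[3.1.0]hexane-3-carboxamide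
Product: 13 (1R,2R,3S,5R)-6,6-dibromo-2-(triethylsilyloxy)bicyclo[3.1.0]hexane-3-carbaldehyde, via aluminium hemiaminal 12 (not isolated)
Conditions: i-Bu2AlH, THF, −78 °C; aq. KNaC4H4O6 work-up
Reagents that add atoms: none
Why: Hydride reduction of a Weinreb amide stops at the chelated tetrahedral aluminium hemiaminal, which releases the aldehyde only on work-up, and the dibromocyclopropane is inert to the hydride at −78 °C.

Step 8
Reactants: 13 (1R,2R,3S,5R)-6,6-dibromo-2-(triethylsilyloxy)bicyclo[3.1.0]hexane-3-carbaldehyde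
Product: 15 2-[(1R,2R,3R,5R)-6,6-dibromo-2-hydroxybicyclo[3.1.0]hexan-3-yl]acetaldehyde, via methyl enol ether 14 (not isolated)
Conditions: MeOCH2PPh3Cl, KN(SiMe3)2, THF, −78 → 0 °C; then 1 M HCl, THF, rt
Reagents that add atoms: (methoxymethyl)triphenylphosphonium chloride, COC[P+](c1ccccc1)(c1ccccc1)c1ccccc1.[Cl-]; water, O
Why: Wittig methoxymethylenation followed by acid hydrolysis of the enol ether is the standard one-carbon homologation of an aldehyde, the acid removes the triethylsilyl ether in the same pot, and no new stereocentre remains in the product.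

Step 9
Reactants: 15 2-[(1R,2R,3R,5R)-6,6-dibromo-2-hydroxybicyclo[3.1.0]hexan-3-yl]acetaldehyde
Product: 17 2-[(1R,2R,3R,5R)-6,6-dibromo-2-hydroxybicyclo[3.1.0]hexan-3-yl]prop-2-enal, via Mannich base 16 (not isolated)
Conditions: CH2=NMe2+ I− (Eschenmoser's salt), Et3N, CH2Cl2, rt
Reagents that add atoms: N,N-dimethylmethyleneiminium iodide, C=[N+](C)C.[I-]
Why: Mannich reaction of the aldehyde with the preformed iminium salt and loss of dimethylamine from the Mannich base (α-methylenation of an aldehyde) installs the exocyclic methylene, and the transient centre of 16 is destroyed.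

Step 10
Reactants: 17 2-[(1R,2R,3R,5R)-6,6-dibromo-2-hydroxybicyclo[3.1.0]hexan-3-yl]prop-2-enal
Product: 19 (1R,2R,3R,5R)-6,6-dibromo-3-[(3S)-3-hydroxyhexa-1,5-dien-2-yl]bicyclo[3.1.0]hexan-2-ol, via borinate ester 18 (not isolated)
Conditions: (−)-Ipc2B(allyl) (2.5 equiv), Et2O, −78 °C; then NaOH, H2O2
Reagents that add atoms: (−)-B-allyldiisopinocampheylborane (from (+)-α-pinene), C=CCB([C@@H]1C[C@@H]2C[C@H]([C@H]1C)C2(C)C)[C@@H]1C[C@@H]2C[C@H]([C@H]1C)C2(C)C
Why: Brown allylboration through a chair transition state is reagent-controlled, and the (−)-reagent should give the (S)-carbinol from this 2-substituted acrolein, as it does from other aldehydes whose substituent outranks allyl.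

Step 11
Reactants: 19 (1R,2R,3R,5R)-6,6-dibromo-3-[(3S)-3-hydroxyhexa-1,5-dien-2-yl]bicyclo[3.1.0]hexan-2-ol
Product: 20 (1R,2R,3R,5R)-6,6-dibromo-3-[(3S)-3-hydroxy-6-methylhepta-1,5-dien-2-yl]bicyclo[3.1.0]hexan-2-ol
Conditions: 2-methylbut-2-ene (excess), second-generation Grubbs catalyst RuCl2(=CHPh)(PCy3)(H2IMes) (5 mol%), CH2Cl2, 35 °C
Reagents that add atoms: 2-methylbut-2-ene, CC=C(C)C
Why: Cross-metathesis of the monosubstituted alkene with excess 2-methylbut-2-ene turns the vinyl group into the isopropylidene terminus, while the 1,1-disubstituted alkene and the cyclopropane do not react and no stereocentre is touched.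

Step 12
Reactants: 20 (1R,2R,3R,5R)-6,6-dibromo-3-[(3S)-3-hydroxy-6-methylhepta-1,5-dien-2-yl]bicyclo[3.1.0]hexan-2-ol; 21 angelic acid
Product: 22 (1R,2R,3R,5R)-6,6-dibromo-3-[(3S)-3-(angeloyloxy)-6-methylhepta-1,5-dien-2-yl]bicyclo[3.1.0]hexan-2-yl angelate
Conditions: 21 (2.6 equiv), 2,4,6-Cl3C6H2COCl (2.6 equiv), Et3N, toluene, rt; then 20, 65 °C
Reagents that add atoms: angelic acid (second equivalent of 21), C/C=C(/C)C(=O)O
Why: Yamaguchi-type acylation of the two secondary hydroxyls, each by one equivalent of the mixed anhydride of angelic acid and run without a nucleophilic catalyst, avoids isomerisation to the tiglate and changes no stereocentre.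

Step 13
Reactants: 22 (1R,2R,3R,5R)-6,6-dibromo-3-[(3S)-3-(angeloyloxy)-6-methylhepta-1,5-dien-2-yl]bicyclo[3.1.0]hexan-2-yl angelate
Product: 25 (1R,5R,6R)-2-bromo-6-hydroxy-5-[(3S)-3-(angeloyloxy)-6-methylhepta-1,5-dien-2-yl]cyclohex-2-en-1-yl angelate, via bromoallyl cation 23 (not isolated), via dioxolanylium ion 24 (not isolated)
Conditions: AgBF4, CH2Cl2, −40 → 0 °C, dark; then THF–H2O, NaHCO3
Reagents that add atoms: water, O
Why: Monovalent silver abstracts the endo bromide while the bond between the two ring-fusion carbons opens in a disrotatory two-electron electrocyclic process, so the carbene carbon becomes target C3 of a six-membered 2-bromoallyl cation (23) and the cyclopentane is expanded by one atom; only the endo bromide can leave because the ring forces inward rotation, so both cyclopropane diastereomers converge. The carbonyl oxygen of the target-C1 angelate then closes the temporary dioxolanylium ring (24) by 5-exo attack on the adjacent allyl terminus C2, which fixes the regiochemistry (C2, not C4) and, because the tether reaches only the face of its own C1–O bond, sets the new C2 stereocentre cis to C1–O. Water adds to the dioxolanylium carbon and the ortho acid collapses with retention at both ring carbons, so the net result is a 1,2-shift of the angelate from O1 to O2 with release of the C1 hydroxyl. The closest known reactions are the silver-promoted ring opening of ring-fused gem-dibromocyclopropanes with capture of the allyl cation by a tethered carbonyl oxygen and the Woodward–Prévost hydrolysis of acyloxonium ions. The selectivity needed is the site of ortho acid collapse: the ester should stay on O2, which is pseudoaxial because the C6 side chain and the C1 oxygen are trans-diequatorial and because of allylic strain with C3–Br, in line with the usual kinetic preference for the axial ester. Water is withheld until the cation is fully captured, so external attack at C4 cannot compete.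

Step 14
Reactants: 25 (1R,5R,6R)-2-bromo-6-hydroxy-5-[(3S)-3-(angeloyloxy)-6-methylhepta-1,5-dien-2-yl]cyclohex-2-en-1-yl angelate
Product: 26 (1S,5R,6R)-6-hydroxy-2-methyl-5-[(3S)-3-(angeloyloxy)-6-methylhepta-1,5-dien-2-yl]cyclohex-2-en-1-yl angelate
Conditions: MeZnCl, Pd(P(t-Bu)3)2 (5 mol%), THF–NMP, rt
Reagents that add atoms: methylzinc chloride, C[Zn]Cl
Why: In this Negishi coupling, oxidative addition of the alkenyl bromide to the bulky monoligated zerovalent palladium should outpace ionisation of the two hindered secondary allylic angelates, the organozinc tolerates the esters, and no stereocentre is affected.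

Step 15
Reactants: 26 (1S,5R,6R)-6-hydroxy-2-methyl-5-[(3S)-3-(angeloyloxy)-6-methylhepta-1,5-dien-2-yl]cyclohex-2-en-1-yl angelate
Product: 27 CNP0296086.5 (target: ring 3,4-epoxide cis to the side chain and trans to the C2 angelate and C1 hydroxyl; side-chain (R)-epoxide)
Conditions: D-fructose-derived Shi ketone (1,2:4,5-di-O-isopropylidene-β-D-erythro-2,3-hexodiulo-2,6-pyranose, stoichiometric), KHSO5 (as 2KHSO5·KHSO4·K2SO4), NaHCO3 (pH about 8), Bu4NHSO4, MeCN–aq. Na2EDTA, 0 °C
Reagents that add atoms: potassium peroxymonosulfate, [K+].[O-]S(=O)(=O)OO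
Why: Shi epoxidation by the chiral dioxirane should reach only the two electron-rich trisubstituted alkenes, giving the side-chain (R)-epoxide under catalyst control and the ring epoxide on the face opposite the pseudoaxial C2 angelate and the C1 hydroxyl, which is also the face this catalyst prefers (matched case), while the 1,1-disubstituted alkene and the angelate double bonds are too unreactive.

**Compound list**

1 | (R)-4-benzyloxazolidin-2-one | O=C1N[C@H](Cc2ccccc2)CO1 | starting material
2 | pent-4-enoyl chloride | C=CCCC(=O)Cl | starting material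
3 | lithium (R)-4-benzyl-2-oxooxazolidin-3-ide | [Li]N1[C@H](Cc2ccccc2)COC1=O | intermediate
4 | (R)-4-benzyl-3-(pent-4-enoyl)oxazolidin-2-one | C=CCCC(=O)N1[C@H](Cc2ccccc2)COC1=O | intermediate
5 | (E)-cinnamaldehyde | O=C/C=C/c1ccccc1 | starting material
6 | (R)-4-benzyl-3-[(2S,3S,4E)-2-allyl-5-phenyl-3-(trimethylsilyloxy)pent-4-enoyl]oxazolidin-2-one | O=C(N1[C@H](Cc2ccccc2)COC1=O)[C@@H](CC=C)[C@@H](O[Si](C)(C)C)/C=C/c1ccccc1 | intermediate
7 | (R)-4-benzyl-3-[(2S,3S,4E)-2-allyl-3-hydroxy-5-phenylpent-4-enoyl]oxazolidin-2-one | O=C(N1[C@H](Cc2ccccc2)COC1=O)[C@@H](CC=C)[C@@H](O)/C=C/c1ccccc1 | intermediate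
8 | (2S,3S,4E)-2-allyl-3-hydroxy-N-methoxy-N-methyl-5-phenylpent-4-enamide | CON(C)C(=O)[C@@H](CC=C)[C@@H](O)/C=C/c1ccccc1 | intermediate
9 | (2S,3S,4E)-2-allyl-N-methoxy-N-methyl-5-phenyl-3-(triethylsilyloxy)pent-4-enamide | CON(C)C(=O)[C@@H](CC=C)[C@@H](O[Si](CC)(CC)CC)/C=C/c1ccccc1 | intermediate
10 | (1S,2S)-N-methoxy-N-methyl-2-(triethylsilyloxy)cyclopent-3-ene-1-carboxamide | CON(C)C(=O)[C@H]1CC=C[C@@H]1O[Si](CC)(CC)CC | intermediate
11 | (1R,2R,3S,5R)-6,6-dibromo-N-methoxy-N-methyl-2-(triethylsilyloxy)bicyclo[3.1.0]hexane-3-carboxamide | CON(C)C(=O)[C@H]1C[C@@H]2[C@H]([C@@H]1O[Si](CC)(CC)CC)C2(Br)Br | intermediate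
12 | diisobutylaluminium hemiaminal of 11 (epimers at the hemiaminal carbon) | CON(C)C(O[Al](CC(C)C)CC(C)C)[C@H]1C[C@@H]2[C@H]([C@@H]1O[Si](CC)(CC)CC)C2(Br)Br | intermediate
13 | (1R,2R,3S,5R)-6,6-dibromo-2-(triethylsilyloxy)bicyclo[3.1.0]hexane-3-carbaldehyde | O=C[C@H]1C[C@@H]2[C@H]([C@@H]1O[Si](CC)(CC)CC)C2(Br)Br | intermediate
14 | (1R,2R,3R,5R)-6,6-dibromo-3-(2-methoxyvinyl)-2-(triethylsilyloxy)bicyclo[3.1.0]hexane (E/Z mixture) | COC=C[C@H]1C[C@@H]2[C@H]([C@@H]1O[Si](CC)(CC)CC)C2(Br)Br | intermediate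
15 | 2-[(1R,2R,3R,5R)-6,6-dibromo-2-hydroxybicyclo[3.1.0]hexan-3-yl]acetaldehyde | O=CC[C@H]1C[C@@H]2[C@H]([C@@H]1O)C2(Br)Br | intermediate
16 | 2-[(1R,2R,3R,5R)-6,6-dibromo-2-hydroxybicyclo[3.1.0]hexan-3-yl]-3-(dimethylamino)propanal (epimers at C2 of the propanal) | O=CC(CN(C)C)[C@H]1C[C@@H]2[C@H]([C@@H]1O)C2(Br)Br | intermediate
17 | 2-[(1R,2R,3R,5R)-6,6-dibromo-2-hydroxybicyclo[3.1.0]hexan-3-yl]prop-2-enal | C=C(C=O)[C@H]1C[C@@H]2[C@H]([C@@H]1O)C2(Br)Br | intermediate
18 | diisopinocampheylborinate of 19 at the side-chain oxygen | C=CC[C@H](OB([C@@H]1C[C@@H]2C[C@H]([C@H]1C)C2(C)C)[C@@H]1C[C@@H]2C[C@H]([C@H]1C)C2(C)C)C(=C)[C@H]1C[C@@H]2[C@H]([C@@H]1O)C2(Br)Br | intermediate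
19 | (1R,2R,3R,5R)-6,6-dibromo-3-[(3S)-3-hydroxyhexa-1,5-dien-2-yl]bicyclo[3.1.0]hexan-2-ol | C=CC[C@H](O)C(=C)[C@H]1C[C@@H]2[C@H]([C@@H]1O)C2(Br)Br | intermediate
20 | (1R,2R,3R,5R)-6,6-dibromo-3-[(3S)-3-hydroxy-6-methylhepta-1,5-dien-2-yl]bicyclo[3.1.0]hexan-2-ol | CC(C)=CC[C@H](O)C(=C)[C@H]1C[C@@H]2[C@H]([C@@H]1O)C2(Br)Br | intermediate
21 | angelic acid, (Z)-2-methylbut-2-enoic acid | C/C=C(/C)C(=O)O | starting material
22 | (1R,2R,3R,5R)-6,6-dibromo-3-[(3S)-3-(angeloyloxy)-6-methylhepta-1,5-dien-2-yl]bicyclo[3.1.0]hexan-2-yl angelate | CC(C)=CC[C@H](OC(=O)/C(C)=C\C)C(=C)[C@H]1C[C@@H]2[C@H]([C@@H]1OC(=O)/C(C)=C\C)C2(Br)Br | intermediate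
23 | 2-bromocyclohex-2-en-1-ylium (allyl cation) tetrafluoroborate bearing the C6 angelate and the side chain | CC(C)=CC[C@H](OC(=O)/C(C)=C\C)C(=C)[C@H]1C[CH+]C(Br)=C[C@@H]1OC(=O)/C(C)=C\C.F[B-](F)(F)F | intermediate
24 | cis-fused 2-[(Z)-but-2-en-2-yl]-1,3-dioxolan-2-ylium tetrafluoroborate on the 2-bromocyclohexene | CC(C)=CC[C@H](OC(=O)/C(C)=C\C)C(=C)[C@H]1CC=C(Br)[C@@H]2OC(/C(C)=C\C)=[O+][C@H]12.F[B-](F)(F)F | intermediate
25 | (1R,5R,6R)-2-bromo-6-hydroxy-5-[(3S)-3-(angeloyloxy)-6-methylhepta-1,5-dien-2-yl]cyclohex-2-en-1-yl angelate | CC(C)=CC[C@H](OC(=O)/C(C)=C\C)C(=C)[C@H]1CC=C(Br)[C@H](OC(=O)/C(C)=C\C)[C@@H]1O | intermediate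
26 | (1S,5R,6R)-6-hydroxy-2-methyl-5-[(3S)-3-(angeloyloxy)-6-methylhepta-1,5-dien-2-yl]cyclohex-2-en-1-yl angelate | CC(C)=CC[C@H](OC(=O)/C(C)=C\C)C(=C)[C@H]1CC=C(C)[C@H](OC(=O)/C(C)=C\C)[C@@H]1O | intermediate
27 | CNP0296086.5, the bis-epoxy bisabolane diangelate | C=C([C@H](C[C@H]1OC1(C)C)OC(=O)/C(C)=C\C)[C@H]1C[C@H]2O[C@@]2(C)[C@H](OC(=O)/C(C)=C\C)[C@@H]1O | target

**Step count and risks**

Total step count: 15. Longest linear sequence: 15 steps (fully linear from 1; 2, 5, 21 and all reagents are commercial).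

Steps most likely to fail:

Step 13. The participating angelate may lose its Z geometry while it is part of the dioxolanylium ion, or the ortho acid may collapse without site selectivity. The fallback sets out from 20 and uses an acetate, which cannot isomerise, as the participating group, bringing in the angelates afterwards. Acetylation of 20 (Ac2O, pyridine) should give the diacetate F1. AgBF4 followed by water should give, through the acetoxonium ion, the ring-expanded 2-bromocyclohexenyl acetate with free C1 hydroxyl F2. Silylation (t-BuMe2SiOTf, 2,6-lutidine) gives the silyl ether F3. Both acetates are removed with i-Bu2AlH at −78 °C to give the diol F4. Yamaguchi-type bis-angeloylation gives the silylated diangelate F5, and HF·pyridine then returns to the route at 25.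

Step 14. Zerovalent palladium may ionise the allylic angelates instead of inserting into the C–Br bond, or the zinc alkoxide may trigger a 1,2-acyl shift. The fallback sets out from 25 and carries out the coupling on a compound without allylic esters. Silylation of 25 gives the silyl ether F5, and i-Bu2AlH removes both angelates to give the diol F4. Negishi methylation of F4 under the same catalyst gives the methylated diol F6. Bis-angeloylation gives the silylated diangelate F7, and HF·pyridine returns to the route at 26.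

Step 15. Oxygen transfer to the deactivated, hindered ring alkene may be slow, may occur on the wrong face, or the buffered medium may cause acyl migration between O2 and O1. The fallback sets out from 26 and separates the two epoxidations, making the ring epoxidation purely substrate-controlled. Shi epoxidation with a limited amount of oxidant should give the side-chain monoepoxide F8. Silylation of the C1 hydroxyl (Et3SiOTf, 2,6-lutidine) gives the silyl ether F9, in which both lower-face oxygens are blocked. mCPBA with NaHCO3 in CH2Cl2 should then epoxidise the ring alkene from the upper face to give the bis-epoxide silyl ether F10. HF·pyridine buffered with pyridine returns to the route at 27.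

Further compounds
F1 | step 13 | diacetate of 20 | CC(C)=CC[C@H](OC(C)=O)C(=C)[C@H]1C[C@@H]2[C@H]([C@@H]1OC(C)=O)C2(Br)Br
F2 | step 13 | (1R,5R,6R)-5-[(3S)-3-acetoxy-6-methylhepta-1,5-dien-2-yl]-2-bromo-6-hydroxycyclohex-2-en-1-yl acetate | CC(C)=CC[C@H](OC(C)=O)C(=C)[C@H]1CC=C(Br)[C@H](OC(C)=O)[C@@H]1O
F3 | step 13 | tert-butyldimethylsilyl ether of F2 | CC(C)=CC[C@H](OC(C)=O)C(=C)[C@H]1CC=C(Br)[C@H](OC(C)=O)[C@@H]1O[Si](C)(C)C(C)(C)C
F4 | step 13 | (1R,5R,6R)-2-bromo-6-(tert-butyldimethylsilyloxy)-5-[(3S)-3-hydroxy-6-methylhepta-1,5-dien-2-yl]cyclohex-2-en-1-ol | CC(C)=CC[C@H](O)C(=C)[C@H]1CC=C(Br)[C@H](O)[C@@H]1O[Si](C)(C)C(C)(C)C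
F5 | step 13 | tert-butyldimethylsilyl ether of 25 | CC(C)=CC[C@H](OC(=O)/C(C)=C\C)C(=C)[C@H]1CC=C(Br)[C@H](OC(=O)/C(C)=C\C)[C@@H]1O[Si](C)(C)C(C)(C)C
F6 | step 14 | (1S,5R,6R)-6-(tert-butyldimethylsilyloxy)-5-[(3S)-3-hydroxy-6-methylhepta-1,5-dien-2-yl]-2-methylcyclohex-2-en-1-ol | CC(C)=CC[C@H](O)C(=C)[C@H]1CC=C(C)[C@H](O)[C@@H]1O[Si](C)(C)C(C)(C)C
F7 | step 14 | tert-butyldimethylsilyl ether of 26 | CC(C)=CC[C@H](OC(=O)/C(C)=C\C)C(=C)[C@H]1CC=C(C)[C@H](OC(=O)/C(C)=C\C)[C@@H]1O[Si](C)(C)C(C)(C)C
F8 | step 15 | side-chain (R)-monoepoxide of 26 | C=C([C@H](C[C@H]1OC1(C)C)OC(=O)/C(C)=C\C)[C@H]1CC=C(C)[C@H](OC(=O)/C(C)=C\C)[C@@H]1O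
F9 | step 15 | triethylsilyl ether of F8 | C=C([C@H](C[C@H]1OC1(C)C)OC(=O)/C(C)=C\C)[C@H]1CC=C(C)[C@H](OC(=O)/C(C)=C\C)[C@@H]1O[Si](CC)(CC)CC
F10 | step 15 | triethylsilyl ether of 27 | C=C([C@H](C[C@H]1OC1(C)C)OC(=O)/C(C)=C\C)[C@H]1C[C@H]2O[C@@]2(C)[C@H](OC(=O)/C(C)=C\C)[C@@H]1O[Si](CC)(CC)CC
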